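The data stem from a simulated flask for an exercise.

The vessel starts with coupling partner and precatalyst, substrate runs in steadily, and the volume grows as it does.

| flask | substrate | coupling partner | precatalyst | remark | time |
|---|---|---|---|---|---|
| delta | 10 mM (fed, over 2.5 h) | 18 mM | 24 µM | run made earlier; the fed solution adds 0.20 times the starting volume |  |
| eta | 40 mM (fed, over 2.5 h) | 18 mM | 24 µM | run made earlier; the fed solution adds 0.20 times the starting volume |  |
| alpha | 20 mM (fed, over 2.5 h) | 18 mM | 12 µM | run made earlier; the fed solution adds 0.20 times the starting volume |  |
| flask | 20 mM (fed, over 2.5 h) | 18.0 mM | 24 µM | the fed solution adds 0.20 times the starting volume | 4.0 h |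

| run | time / h | product / % | substrate / % |
|---|---|---|---|
| delta | 0.417 | 15.1 | 2.9 |
| delta | 0.833 | 32.2 | 0.8 |
| delta | 1.33 | 51.9 | 0.6 |
| delta | 1.50 | 58.4 | 0 |
| delta | 2.00 | 79.8 | 0.4 |
| delta | 2.50 | 100.9 | 2.2 |
| eta | 0.200 | 4.0 | 4.6 |
| eta | 0.333 | 7.8 | 7.3 |
| eta | 0.500 | 12.1 | 8.3 |
| eta | 0.833 | 21.1 | 13.7 |
| eta | 1.33 | 26.4 | 27.8 |
| eta | 2.50 | 38.7 | 61.7 |
| alpha | 0.500 | 10.2 | 10.0 |
| alpha | 1.00 | 26.2 | 15.8 |
| alpha | 1.33 | 31.8 | 18.5 |
| alpha | 2.00 | 47.5 | 32.4 |
| alpha | 2.50 | 51.2 | 46.8 |

(readings scatter by 1 percentage point)

1. why nothing more happens at 4.0 h, or that something still does (it is still moving / the coupling partner has run out first / no working catalyst is left / all of the substrate has reacted / forward and back rates have come level)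
2. the product standing at 4.0 h, as a percentage of the substrate charged

- amounts are per litre of the starting volume; all of the dose is in the solution fed
- the numbers in the tables scatter by 1 percentage point (one standard deviation)
- steps that have been proposed: coupling partner + free catalyst -> catalyst intermediate A; catalyst intermediate A -> catalyst intermediate B; substrate + catalyst intermediate B -> catalyst intermediate C; catalyst intermediate C -> catalyst intermediate D; catalyst intermediate D -> free catalyst + product; precatalyst <-> free catalyst
- the reaction counts as stopped when no species that holds the substrate changes by six tenths of a point or more over the second half of the time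
- percentages count the whole charge, also what has not yet gone in

In the delta run, substrate stays at or below 2.9% while product keeps pace with the feed. In the eta run, with the same catalyst charge as your flask, product slows while substrate climbs to 61.7%. So take the rate there as proportional to the partner's concentration. Eta's last reading leaves 2.52 mM of partner after a volume-weighted time (the integral of dt over relative volume) of 2.28 h. That gives a reading of the partner clearance, the fraction of partner consumed per hour at starting volume with this catalyst charge:

clearance = ln(partner charge / partner left) / weighted time = 0.863 h⁻¹

Your flask has two ceilings. With an infinitely fast catalyst, product stops at the charge of the coupling partner, the limiting reagent, which is 90.0%. Over 3.53 h of weighted time, clearance acting from the start takes product to 85.7%. The real rate obeys both, so the flask lies below both. It starts with capacity 15.5 mM h⁻¹, above the feed of 8.00 mM h⁻¹, so product first follows the feed. Control passes to clearance when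

clearance × (partner charge − feed × t) = feed × relative volume at t

which gives t = 0.998 h, with 10.0 mM of partner left. The remaining 2.57 h of weighted time leaves 1.09 mM. My reckoning is therefore 84.5% product, still forming at 0.785 mM h⁻¹.

The forecast answers it is still moving, with 85% product, and of the rate per catalyst at equal product it says that this “points away from catalyst death and toward coupling partner depletion”.

The flask answers it is still moving, with 84.6% product.

    coupling partner + free catalyst → catalyst intermediate A (k = 39.0 M⁻¹ s⁻¹)
    catalyst intermediate A → catalyst intermediate B (k = 70.0 s⁻¹)
    substrate + catalyst intermediate B → catalyst intermediate C (k = 850 M⁻¹ s⁻¹)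
    catalyst intermediate C → catalyst intermediate D (k = 3.50 s⁻¹)
    catalyst intermediate D → free catalyst + product (k = 35.0 s⁻¹)
    precatalyst ⇌ free catalyst (K = 0.370, k = 7.40 × 10⁻⁴ s⁻¹)

The reckoning left 6.07% of the partner in your flask, which holds 6.0%. Now take the neighbour with 4.5 mM of coupling partner. Its starting capacity of 3.88 mM h⁻¹ lies below the feed, so the reckoning has no feed-following stretch and clearance acts from the start. That predicts 4.75% of its partner left and 21.4% product. The neighbour holds 4.6% of its partner and 21.5% product.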